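## Retrosynthetic overview

- The plan rests on ring A (C1–C5, C10): cis carboxyls C19 (on quaternary C4) and C6 (on C5) lie next to quaternary C10, so C3–C4 and C5–C10 are the two bonds of a [4+2] union between a 1-methylbutadienyl group on C9 (C10=C1–C2=C3) and a methylbutenedioate (C5=C4).
- After the cycloaddition: hydrogenation/debenzylation, C16 methylenation, inversion of C5 through the cis anhydride, then release and oxidation of C7–OH and C11–OH.
- The diene comes from a C9 ethynyl group (Zr-catalysed methylalumination, Negishi vinylation); the bicyclo[3.2.1]octane is closed before that by Dieckmann condensation (C15 to C16).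
- C9 and C8 are set on ring C by anti conjugate addition of vinyl to a C8=C9 enoate and trans alkylation of the C8 enolate; absolute configuration comes from chiral-base desymmetrisation of a meso 5-oxocyclohexane-1,3-dicarboxylate.
- Ring order: C (from dimethyl 5-hydroxyisophthalate), then D, then A.

Key step: step 18

Remark: atoms carry ent-kaurane numbers (ring C = C8, C9, C11–C14; ring D = C8, C14, C13, C16, C15; on ring C "exo" is the face of C14 and "endo" the face of the C15–C16 bridge); the (R,R) lithium amide of step 3 is assumed to remove the C9 proton that leads to 4, and its (S,S) antipode is used if the sense proves opposite.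

## Route

Step 1
Reactants: 1 dimethyl 5-hydroxyisophthalate
Product: 2 dimethyl all-cis-5-hydroxycyclohexane-1,3-dicarboxylate (meso)
Conditions: H2 (50 bar), Rh/Al2O3, MeOH, AcOH (cat.), 60 °C
Reagents that add atoms: none
Why: Heterogeneous arene hydrogenation delivers hydrogen to one face of the adsorbed ring, so the all-cis meso cyclohexanol should predominate and is purified by crystallisation.

Step 2
Reactants: 2 dimethyl all-cis-5-hydroxycyclohexane-1,3-dicarboxylate
Product: 3 dimethyl cis-5-oxocyclohexane-1,3-dicarboxylate (meso)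
Conditions: TEMPO (cat.), KBr (cat.), NaOCl, NaHCO3, CH2Cl2/H2O, 0 °C
Reagents that add atoms: none
Why: Oxoammonium (TEMPO/hypochlorite) oxidation of the secondary alcohol is mild enough to leave the ester-bearing centres alone, and the diequatorial cis diester is the stable isomer in any case.

Step 3
Reactants: 3 dimethyl cis-5-oxocyclohexane-1,3-dicarboxylate
Product: 4 dimethyl (1S,3R)-5-(trimethylsilyloxy)cyclohex-4-ene-1,3-dicarboxylate (enol double bond C9=C11)
Conditions: lithium (R,R)-bis(1-phenylethyl)amide (from the amine, n-BuLi), LiCl, TMSCl (in situ quench), THF, −100 °C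
Reagents that add atoms: chlorotrimethylsilane, C[Si](C)(C)Cl
Why: Enantioselective deprotonation of a meso cis-3,5-disubstituted cyclohexanone by a chiral lithium amide with internal silyl trapping removes one of the two enantiotopic axial α-protons (ketone α-protons go faster than ester α-protons), which fixes both the absolute configuration (C13 S) and the enolisation site (C9).

Step 4
Reactants: 4 dimethyl (1S,3R)-5-(trimethylsilyloxy)cyclohex-4-ene-1,3-dicarboxylate
Product: 5 dimethyl (1S)-5-oxocyclohex-3-ene-1,3-dicarboxylate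
Conditions: Pd(OAc)2 (1.05 equiv), MeCN, rt
Reagents that add atoms: none
Why: Saegusa–Ito oxidation, in which the palladium enolate at C9 can lose only the β-hydrogen on C8, so the C11(=O)–C9=C8 enone forms regiospecifically and C13 is untouched.

Step 5
Reactants: 5 dimethyl (1S)-5-oxocyclohex-3-ene-1,3-dicarboxylate
Product: 6 dimethyl (1S,5S)-5-hydroxycyclohex-3-ene-1,3-dicarboxylate (hydroxyl cis to the C13 ester)
Conditions: NaBH4, CeCl3·7H2O, MeOH, −78 °C
Reagents that add atoms: none
Why: Luche 1,2-reduction with axial hydride delivery to the half-chair that holds the C13 ester equatorial should give the cis allylic alcohol, as is usual for 5-substituted cyclohexenones.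

Step 6
Reactants: 6 dimethyl (1S,5S)-5-hydroxycyclohex-3-ene-1,3-dicarboxylate
Product: 7 dimethyl (1S,5S)-5-(tert-butyldimethylsilyloxy)cyclohex-3-ene-1,3-dicarboxylate
Conditions: TBSCl, imidazole, DMF, rt
Reagents that add atoms: tert-butyldimethylsilyl chloride, CC(C)(C)[Si](C)(C)Cl
Why: Standard silylation of the allylic alcohol gives the bulky C11 ether that directs the next step and later keeps C11 at the alcohol level until the end.

Step 7
Reactants: 7 dimethyl (1S,5S)-5-(tert-butyldimethylsilyloxy)cyclohex-3-ene-1,3-dicarboxylate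
Product: 8 methyl (1S,3S,4S)-3-(tert-butyldimethylsilyloxy)-5-[methoxy(trimethylsilyloxy)methylidene]-4-vinylcyclohexane-1-carboxylate (silyl ketene acetal at C8, vinyl on C9 trans to OTBS)
Conditions: CH2=CHMgBr, CuBr·SMe2 (10 mol%), TMSCl, THF, −78 °C; Et3N, pentane, filtration
Reagents that add atoms: vinylmagnesium bromide, C=C[Mg]Br; chlorotrimethylsilane, C[Si](C)(C)Cl
Why: Copper-catalysed, TMSCl-accelerated conjugate addition of the vinyl Grignard reagent to the enoate should occur at C9 anti to the neighbouring C11 silyloxy group (and to the C13 ester on the same face), which sets C9 and stores the C8 ester enolate regiospecifically as its silyl ketene acetal.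

Step 8
Reactants: 8 silyl ketene acetal
Product: 9 dimethyl (1R,3S,5S,6S)-5-(tert-butyldimethylsilyloxy)-1-(2-methoxy-2-oxoethyl)-6-vinylcyclohexane-1,3-dicarboxylate (kaurane 8R,9S,11S,13S)
Conditions: BrCH2CO2Me, TBAT (tetrabutylammonium difluorotriphenylsilicate), THF, −78 °C → rt
Reagents that add atoms: methyl bromoacetate, COC(=O)CBr
Why: Fluoride-induced regiospecific alkylation of a silyl ketene acetal, in which allylic 1,3-strain with the exocyclic enolate holds the C9 vinyl group axial so that the bromoacetate enters trans to it, creating quaternary C8 with the C15 arm cis to the C13 ester while the C13 α-proton never meets base.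

Step 9
Reactants: 9 vinyl triester
Product: 10 dimethyl (1R,3S,5S,6S)-5-(tert-butyldimethylsilyloxy)-6-formyl-1-(2-methoxy-2-oxoethyl)cyclohexane-1,3-dicarboxylate
Conditions: O3, CH2Cl2/MeOH, −78 °C; PPh3
Reagents that add atoms: ozone, [O-][O+]=O
Why: Ozonolysis of the only alkene with reductive work-up gives the C9 aldehyde (C10) under neutral conditions that should not epimerise C9.

Step 10
Reactants: 10 aldehyde triester
Product: 11 dimethyl (1R,3S,5S,6S)-5-(tert-butyldimethylsilyloxy)-6-ethynyl-1-(2-methoxy-2-oxoethyl)cyclohexane-1,3-dicarboxylate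
Conditions: TMSCHN2, n-BuLi, THF, −78 °C → 0 °C
Reagents that add atoms: (trimethylsilyl)diazomethane, C[Si](C)(C)C=[N+]=[N-]
Why: Colvin rearrangement, in which lithiated TMS-diazomethane adds to the aldehyde at −78 °C (esters are not attacked), and Peterson elimination followed by 1,2-hydride shift of the alkylidene carbene gives the terminal alkyne without exposing C9 to equilibrating base.

Step 11
Reactants: 11 alkyne triester
Product: 12 dimethyl 3-endo-(tert-butyldimethylsilyloxy)-2-exo-ethynyl-6-oxobicyclo[3.2.1]octane-1,7-dicarboxylate (β-keto ester, C15 epimers/enol; other centres as in 11)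
Conditions: NaH (3 equiv), MeOH (cat.), THF, 0 → 60 °C; AcOH
Reagents that add atoms: none
Why: Dieckmann condensation of the C15 ester enolate onto the cis C13 ester carbonyl (C16) closes five-membered ring D as the bridge across C8 and C13, and the equilibrium should settle on this isomer because it alone gives an enolisable β-keto ester (closure from C13 onto the arm ester is reversible).

Step 12
Reactants: 12 bicyclic β-keto ester
Product: 13 methyl 3-endo-(tert-butyldimethylsilyloxy)-2-exo-ethynyl-6-oxobicyclo[3.2.1]octane-1-carboxylate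
Conditions: LiCl, DMSO, H2O, 140 °C
Reagents that add atoms: none
Why: Krapcho dealkoxycarbonylation removes only the ester activated by the β-ketone, leaving the neopentyl C7 ester on C8.

Step 13
Reactants: 13 keto ester
Product: 14 3-endo-(tert-butyldimethylsilyloxy)-2-exo-ethynyl-1-(hydroxymethyl)bicyclo[3.2.1]octan-6-ol (C16 hydroxyl expected on the face turned to C11)
Conditions: LiAlH4, THF, 0 °C → rt
Reagents that add atoms: none
Why: Hydride reduction turns the C7 ester into the primary alcohol and at the same time reduces the C16 ketone from its open face, which is harmless because C16 is re-oxidised in step 16 and its configuration is irrelevant.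

Step 14
Reactants: 14 diol
Product: 15 3-endo-(tert-butyldimethylsilyloxy)-1-[(tert-butyldiphenylsilyloxy)methyl]-2-exo-ethynylbicyclo[3.2.1]octan-6-ol
Conditions: TBDPSCl, imidazole, CH2Cl2, 0 °C
Reagents that add atoms: tert-butyldiphenylsilyl chloride, CC(C)(C)[Si](Cl)(c1ccccc1)c1ccccc1
Why: Selective silylation, as the bulky silyl chloride should take the primary C7 hydroxyl and leave the crowded secondary C16 hydroxyl free.

Step 15
Reactants: 15 alkynyl alcohol
Product: 17 C16 alcohol bearing the (2E)-penta-2,4-dien-2-yl group on C9, via C1-dimethylalanyl alkene 16 (not isolated)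
Conditions: AlMe3 (4 equiv), Cp2ZrCl2 (0.3 equiv), CH2Cl2, 0 °C → rt; then CH2=CHBr, ZnCl2, Pd(PPh3)4 (5 mol%), THF, rt
Reagents that add atoms: trimethylaluminium, C[Al](C)C; vinyl bromide, C=CBr
Why: Zirconium-catalysed syn methylalumination places methyl on C10 and aluminium on C1, and Negishi coupling with vinyl bromide goes with retention, so the E diene with C20 cis to the vinyl group should form stereospecifically while the C16 hydroxyl rides as its aluminium alkoxide.

Step 16
Reactants: 17 dienyl alcohol
Product: 18 (8R,9S,11S,13S)-3-endo-(tert-butyldimethylsilyloxy)-1-[(tert-butyldiphenylsilyloxy)methyl]-2-exo-[(2E)-penta-2,4-dien-2-yl]bicyclo[3.2.1]octan-6-one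
Conditions: Dess–Martin periodinane, NaHCO3, CH2Cl2, rt
Reagents that add atoms: none
Why: Buffered Dess–Martin oxidation restores the C16 ketone without touching the acid-sensitive diene or the silyl ethers.

Step 17
Reactants: 19 mesaconic acid
Product: 20 dibenzyl mesaconate
Conditions: BnBr, K2CO3, DMF, rt
Reagents that add atoms: benzyl bromide, BrCc1ccccc1
Why: Carboxylate O-alkylation (SN2) keeps the E geometry and gives esters that can later be removed from two very hindered positions by hydrogenolysis.

Step 18
Reactants: 18 bicyclic diene ketone; 20 dibenzyl mesaconate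
Product: 21 dibenzyl (4R,5R,8R,9S,10S,11S,13S) ring A cyclohexene diester (C1=C2; C19 ester cis to C20, C6 ester trans to both)
Conditions: Et2AlCl (2.5 equiv), 20 (3 equiv), CH2Cl2, −40 °C → rt
Reagents that add atoms: none
Why: Et2AlCl-promoted normal-demand Diels–Alder reaction, concerted but asynchronous (C3–C4 ahead of C5–C10, with positive charge building at the tertiary allylic terminus C10), of the type known for 1,1-disubstituted 1,3-dienes with fumarate and mesaconate esters. Ring A is closed as a cyclohexene in one intermolecular [4+2] event, both σ-bonds forming suprafacially on diene and dienophile. The orientation needed joins C10 to the CH carbon C5: the two fully substituted carbons C10 and C4 cannot be brought together, and aluminium on the less hindered C6 ester makes C4 the electrophilic β-carbon for the unsubstituted terminus C3. C4 is set by the exo position of the C19 ester (C18 endo), which puts C19 cis to the inside methyl C20, and C5 by the endo position of the complexed C6 ester, preferred because only then does H5 rather than a carboxyl face C20; C6 therefore ends trans to C19 and is corrected in step 21. C10 is set by the diene face: with H9 turned toward C20 (least allylic 1,2-strain), quaternary C8 with its CH2OTBDPS arm stands anti to the incoming dienophile and C11, whose axial silyloxy group points away toward the C15–C16 bridge, is the small inside group, so C5 should bond on the face opposite C8. The Z-methyl lowers the s-cis population, hence the Lewis acid, one equivalent of which is held by the C16 ketone.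

Step 19
Reactants: 21 cycloadduct
Product: 22 saturated trans-diacid (C19 and C6 acids, C16 ketone, both silyl ethers)
Conditions: H2 (4 bar), Pd(OH)2/C, EtOAc, rt
Reagents that add atoms: none
Why: Catalytic hydrogenation saturates the C1=C2 alkene and cleaves both benzyl esters by hydrogenolysis in one operation, which is possible only because C16 is still a ketone.

Step 20
Reactants: 22 keto diacid
Product: 23 C16-methylene trans-diacid
Conditions: Ph3PCH3Br, KOtBu (6 equiv each), THF, 0 → 50 °C; citric acid work-up
Reagents that add atoms: methyltriphenylphosphonium bromide, C[P+](c1ccccc1)(c1ccccc1)c1ccccc1.[Br-]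
Why: Wittig methylenation with excess ylide works on the dicarboxylate of a bicyclo[3.2.1]octan-6-one (the carboxylates are inert) and should attack the unhindered C16 carbonyl from the face of C14.

Step 21
Reactants: 23 trans-diacid
Product: 25 cis-fused C19/C6 cyclic anhydride (5S), via C6 mixed acetic anhydride 24 (not isolated)
Conditions: Ac2O, Et3N, DMAP (cat.), toluene, 100 °C
Reagents that add atoms: none
Why: Epimerising anhydride formation: the trans diacid cannot close (carboxyls diaxial), so its C6 mixed anhydride enolises at C5 under base and is drained irreversibly into the cis-fused anhydride, which inverts C5 to the target configuration under non-acidic conditions that spare the exocyclic alkene.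

Step 22
Reactants: 25 cis anhydride
Product: 27 cis-diacid diol (C7–OH and C11–OH free), via bis-silyl cis-diacid 26 (not isolated)
Conditions: LiOH, THF/H2O, rt; 1 M HCl to pH 3 (0 °C), extraction; then TBAF, THF, 50 °C
Reagents that add atoms: lithium hydroxide, [Li+].[OH-]
Why: Saponification opens the anhydride first so that no acylating group is present when fluoride frees the two hydroxyls, and the axial C11 oxygen, anti to C10, cannot lactonise onto C6.

Step 23
Reactants: 27 diol diacid
Product: 28 target, (4R,5S,8R,9S,10S,13S)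
Conditions: Dess–Martin periodinane (3 equiv), CH2Cl2/MeCN, rt
Reagents that add atoms: none
Why: Dess–Martin oxidation tolerates free carboxylic acids and should convert the neopentyl C7 alcohol into the non-enolisable aldehyde and the C11 alcohol into the ketone under conditions too mild to epimerise C9.

## Compound list

1 | dimethyl 5-hydroxyisophthalate | COC(=O)c1cc(O)cc(c1)C(=O)OC | starting material
2 | dimethyl all-cis-5-hydroxycyclohexane-1,3-dicarboxylate (meso) | COC(=O)[C@H]1C[C@@H](O)C[C@@H](C(=O)OC)C1 | intermediate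
3 | dimethyl cis-5-oxocyclohexane-1,3-dicarboxylate (meso) | COC(=O)[C@H]1CC(=O)C[C@@H](C(=O)OC)C1 | intermediate
4 | dimethyl (1S,3R)-5-(trimethylsilyloxy)cyclohex-4-ene-1,3-dicarboxylate | COC(=O)[C@H]1C=C(O[Si](C)(C)C)C[C@@H](C(=O)OC)C1 | intermediate
5 | dimethyl (1S)-5-oxocyclohex-3-ene-1,3-dicarboxylate | COC(=O)C1=CC(=O)C[C@@H](C(=O)OC)C1 | intermediate
6 | dimethyl (1S,5S)-5-hydroxycyclohex-3-ene-1,3-dicarboxylate | COC(=O)C1=C[C@@H](O)C[C@@H](C(=O)OC)C1 | intermediate
7 | dimethyl (1S,5S)-5-(tert-butyldimethylsilyloxy)cyclohex-3-ene-1,3-dicarboxylate | COC(=O)C1=C[C@@H](O[Si](C)(C)C(C)(C)C)C[C@@H](C(=O)OC)C1 | intermediate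
8 | methyl (1S,3S,4S)-3-(tert-butyldimethylsilyloxy)-5-[methoxy(trimethylsilyloxy)methylidene]-4-vinylcyclohexane-1-carboxylate | COC(O[Si](C)(C)C)=C1[C@H](C=C)[C@@H](O[Si](C)(C)C(C)(C)C)C[C@@H](C(=O)OC)C1 | intermediate
9 | dimethyl (1R,3S,5S,6S)-5-(tert-butyldimethylsilyloxy)-1-(2-methoxy-2-oxoethyl)-6-vinylcyclohexane-1,3-dicarboxylate | COC(=O)C[C@@]1(C(=O)OC)[C@H](C=C)[C@@H](O[Si](C)(C)C(C)(C)C)C[C@@H](C(=O)OC)C1 | intermediate
10 | dimethyl (1R,3S,5S,6S)-5-(tert-butyldimethylsilyloxy)-6-formyl-1-(2-methoxy-2-oxoethyl)cyclohexane-1,3-dicarboxylate | COC(=O)C[C@@]1(C(=O)OC)[C@H](C=O)[C@@H](O[Si](C)(C)C(C)(C)C)C[C@@H](C(=O)OC)C1 | intermediate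
11 | dimethyl (1R,3S,5S,6S)-5-(tert-butyldimethylsilyloxy)-6-ethynyl-1-(2-methoxy-2-oxoethyl)cyclohexane-1,3-dicarboxylate | COC(=O)C[C@@]1(C(=O)OC)[C@H](C#C)[C@@H](O[Si](C)(C)C(C)(C)C)C[C@@H](C(=O)OC)C1 | intermediate
12 | dimethyl 3-endo-(tert-butyldimethylsilyloxy)-2-exo-ethynyl-6-oxobicyclo[3.2.1]octane-1,7-dicarboxylate | O=C1C(C(=O)OC)[C@]2(C(=O)OC)C[C@H]1C[C@H](O[Si](C)(C)C(C)(C)C)[C@H]2C#C | intermediate
13 | methyl 3-endo-(tert-butyldimethylsilyloxy)-2-exo-ethynyl-6-oxobicyclo[3.2.1]octane-1-carboxylate | O=C1C[C@]2(C(=O)OC)C[C@H]1C[C@H](O[Si](C)(C)C(C)(C)C)[C@H]2C#C | intermediate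
14 | 3-endo-(tert-butyldimethylsilyloxy)-2-exo-ethynyl-1-(hydroxymethyl)bicyclo[3.2.1]octan-6-ol | O[C@H]1C[C@]2(CO)C[C@H]1C[C@H](O[Si](C)(C)C(C)(C)C)[C@H]2C#C | intermediate
15 | 3-endo-(tert-butyldimethylsilyloxy)-1-[(tert-butyldiphenylsilyloxy)methyl]-2-exo-ethynylbicyclo[3.2.1]octan-6-ol | O[C@H]1C[C@]2(CO[Si](c3ccccc3)(c4ccccc4)C(C)(C)C)C[C@H]1C[C@H](O[Si](C)(C)C(C)(C)C)[C@H]2C#C | intermediate
16 | C1-dimethylalanyl alkene (E-2-methylalkenylalane, C16 aluminium alkoxide) | C[Al](C)O[C@H]1C[C@]2(CO[Si](c3ccccc3)(c4ccccc4)C(C)(C)C)C[C@H]1C[C@H](O[Si](C)(C)C(C)(C)C)[C@H]2/C(C)=C/[Al](C)C | intermediate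
17 | 3-endo-(tert-butyldimethylsilyloxy)-1-[(tert-butyldiphenylsilyloxy)methyl]-2-exo-[(2E)-penta-2,4-dien-2-yl]bicyclo[3.2.1]octan-6-ol | O[C@H]1C[C@]2(CO[Si](c3ccccc3)(c4ccccc4)C(C)(C)C)C[C@H]1C[C@H](O[Si](C)(C)C(C)(C)C)[C@H]2/C(C)=C/C=C | intermediate
18 | (8R,9S,11S,13S) bicyclic diene ketone: 3-endo-(tert-butyldimethylsilyloxy)-1-[(tert-butyldiphenylsilyloxy)methyl]-2-exo-[(2E)-penta-2,4-dien-2-yl]bicyclo[3.2.1]octan-6-one | O=C1C[C@]2(CO[Si](c3ccccc3)(c4ccccc4)C(C)(C)C)C[C@H]1C[C@H](O[Si](C)(C)C(C)(C)C)[C@H]2/C(C)=C/C=C | intermediate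
19 | mesaconic acid, (E)-2-methylbut-2-enedioic acid | OC(=O)/C=C(\C)C(=O)O | starting material
20 | dibenzyl mesaconate | O=C(OCc1ccccc1)/C=C(\C)C(=O)OCc1ccccc1 | intermediate
21 | dibenzyl (4R,5R,10S) 4,10-dimethyl-10-(bicyclyl)cyclohex-1-ene-4,5-dicarboxylate (ring A cycloadduct, kaurane numbering; bicycle as in 18) | O=C1C[C@]2(CO[Si](c3ccccc3)(c4ccccc4)C(C)(C)C)C[C@H]1C[C@H](O[Si](C)(C)C(C)(C)C)[C@H]2[C@]1(C)C=CC[C@@](C)(C(=O)OCc5ccccc5)[C@@H]1C(=O)OCc1ccccc1 | intermediate
22 | saturated trans-diacid with C16 ketone (5R) | O=C1C[C@]2(CO[Si](c3ccccc3)(c4ccccc4)C(C)(C)C)C[C@H]1C[C@H](O[Si](C)(C)C(C)(C)C)[C@H]2[C@]1(C)CCC[C@@](C)(C(=O)O)[C@@H]1C(=O)O | intermediate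
23 | C16-methylene trans-diacid (5R) | C=C1C[C@]2(CO[Si](c3ccccc3)(c4ccccc4)C(C)(C)C)C[C@H]1C[C@H](O[Si](C)(C)C(C)(C)C)[C@H]2[C@]1(C)CCC[C@@](C)(C(=O)O)[C@@H]1C(=O)O | intermediate
24 | C6 mixed acetic anhydride of 23 | C=C1C[C@]2(CO[Si](c3ccccc3)(c4ccccc4)C(C)(C)C)C[C@H]1C[C@H](O[Si](C)(C)C(C)(C)C)[C@H]2[C@]1(C)CCC[C@@](C)(C(=O)O)[C@@H]1C(=O)OC(C)=O | intermediate
25 | cis-fused C19/C6 cyclic anhydride (4R,5S) | C=C1C[C@]2(CO[Si](c3ccccc3)(c4ccccc4)C(C)(C)C)C[C@H]1C[C@H](O[Si](C)(C)C(C)(C)C)[C@H]2[C@]1(C)CCC[C@@]3(C)C(=O)OC(=O)[C@@H]13 | intermediate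
26 | bis-silyl cis-diacid (5S) | C=C1C[C@]2(CO[Si](c3ccccc3)(c4ccccc4)C(C)(C)C)C[C@H]1C[C@H](O[Si](C)(C)C(C)(C)C)[C@H]2[C@]1(C)CCC[C@@](C)(C(=O)O)[C@H]1C(=O)O | intermediate
27 | cis-diacid diol (C7–OH, C11–OH) | C=C1C[C@]2(CO)C[C@H]1C[C@H](O)[C@H]2[C@]1(C)CCC[C@@](C)(C(=O)O)[C@H]1C(=O)O | intermediate
28 | CNP0408869.1, (4R,5S,8R,9S,10S,13S) | C=C1C[C@]2(C=O)C[C@H]1CC(=O)[C@H]2[C@]1(C)CCC[C@@](C)(C(=O)O)[C@H]1C(=O)O | target

## Step count and risks

Total step count: 23. Longest linear sequence: 22 steps (steps 1–16 and 18–23; step 17 is the side branch).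

**Step 18 (Diels–Alder).** The Z-methyl keeps the s-cis diene scarce and both new bonds go to crowded carbons. Cycloaddition may therefore be slower than aluminium-induced isomerisation or oligomerisation of the diene, may leak into the orientation with the C19 ester endo, or may show weak facial discrimination at C10.

**Step 11 (Dieckmann ring closure).** The chair that reacts must hold the C8 arm, the C13 ester and the C11 silyloxy group 1,3,5-syn-axial, so closure may be slow and intermolecular Claisen condensation or unproductive C13 epimerisation may take over.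
Fallback: from 11, TBAF frees the C11 alkoxide, which should lactonise onto the cis C13 ester to give the bridged lactone diester F1. LiHMDS (2.2 equiv, THF, −78 → 0 °C) then forms the C15 enolate directly beneath the lactone carbonyl; transannular Claisen acylation with loss of the C11 alkoxide gives the hydroxy β-keto ester F2. TBSOTf/2,6-lutidine followed by mild acidic work-up returns to 12.

**Step 21 (C5 inversion via the anhydride).** Enolisation at C5, flanked by two quaternary carbons, may be too slow, leaving acyclic mixed anhydrides of the trans diacid, and prolonged heating may move the C16 exocyclic alkene into the ring.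
Fallback: from 23, TMSCHN2 (toluene/MeOH) gives the trans dimethyl ester F3. LDA/HMPA (THF, −78 → 0 °C) forms the C6 ester enolate, and kinetic protonation with AcOH at −78 °C, on the face away from the syn-axial C19 and C20 groups, should give the cis dimethyl ester F4. LiI in 2,6-lutidine (reflux) removes both methyl groups and rejoins the route at 26, which is desilylated as in the second stage of step 22.

Further compounds
F1 | step 11 | bridged C11-O/C16 lactone diester (6-oxabicyclo[3.2.1]octan-7-one with C8 ester, C8 acetate arm and C9 ethynyl) | COC(=O)C[C@@]1(C(=O)OC)[C@H](C#C)[C@H]2OC(=O)[C@H](C2)C1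
F2 | step 11 | dimethyl 2-exo-ethynyl-3-endo-hydroxy-6-oxobicyclo[3.2.1]octane-1,7-dicarboxylate | O=C1C(C(=O)OC)[C@]2(C(=O)OC)C[C@H]1C[C@H](O)[C@H]2C#C
F3 | step 21 | trans dimethyl ester of 23 (5R) | C=C1C[C@]2(CO[Si](c3ccccc3)(c4ccccc4)C(C)(C)C)C[C@H]1C[C@H](O[Si](C)(C)C(C)(C)C)[C@H]2[C@]1(C)CCC[C@@](C)(C(=O)OC)[C@@H]1C(=O)OC
F4 | step 21 | cis dimethyl ester (5S) | C=C1C[C@]2(CO[Si](c3ccccc3)(c4ccccc4)C(C)(C)C)C[C@H]1C[C@H](O[Si](C)(C)C(C)(C)C)[C@H]2[C@]1(C)CCC[C@@](C)(C(=O)OC)[C@H]1C(=O)OC
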